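The cyclohexene ring (C1 = carbinol carbon bearing C7H2OBz, C2=C3, C4–OBz, C5, C6) is read as two divinylcarbinol units, C2–C1–C6 and C3–C4–C5, joined by two rungs, C2=C3 and C5–C6. Because C7 and the C4 oxygen lie on the same ring face, the units can be tied O7–Si–O4. One ruthenium catalyst then closes both rungs of this acyclic tetraene as alkenes by two ring-closing metatheses. This gives a bridged, achiral cyclohexa-1,4-diene that cannot aromatise. Desymmetrising hydroxy-directed epoxidation of one alkene and benzoate-assisted anti hydrolysis turn the C5=C6 rung into the trans-diol and set all four stereocentres.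

Key step: step 3

Numbering: all compounds keep the atom numbers C1–C7 given above. The "upper face" is the ring face that carries C7 and the oxygen on C4.
Assumption: one enantiomer of the ligand of step 6 is taken to direct oxygen to the alkene numbered C5=C6. A calibration run settles the choice.

Step 1
Reactants: 1 ethyl glycolate; 2 vinylmagnesium bromide
Product: 3 2-ethenylbut-3-ene-1,2-diol
Conditions: 2 (3.5 equiv), THF, 0 °C to rt; then H2O
Reagents that add atoms: none
Why: Double Grignard addition to the ester (one further equivalent is spent on the free hydroxyl) gives the tertiary divinylcarbinol, and no stereocentre is formed.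

Step 2
Reactants: 4 penta-1,4-dien-3-ol; 3 2-ethenylbut-3-ene-1,2-diol
Product: 6 mixed bis-alkoxysilane tetraene, via chlorosilane 5 (not isolated)
Conditions: iPr2SiCl2 (1.0 equiv), Et3N, CH2Cl2, −78 to 0 °C; then 3, Et3N, DMAP (cat.), 0 °C to rt
Reagents that add atoms: dichlorodi(propan-2-yl)silane CC(C)[Si](Cl)(Cl)C(C)C
Why: Stepwise silyl ether formation at a dichlorosilane (temporary silicon tether): the hindered secondary alcohol 4 should stop at monochloride 5, whose Si–Cl bond is then taken by the primary hydroxyl of 3 while the tertiary hydroxyl stays free, and no stereocentre is formed.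

Step 3
Reactants: 6 mixed bis-alkoxysilane tetraene
Product: 8 bridged diene 3,3-di(propan-2-yl)-2,4-dioxa-3-silabicyclo[4.2.2]deca-7,9-dien-6-ol, via eight-membered silaketal 7 (not isolated)
Conditions: second-generation Grubbs catalyst (2 × 5 mol %), 1,4-benzoquinone (10 mol %), toluene (1 mM), 80 °C, closed flask under Ar
Reagents that add atoms: none
Why: Ring-closing olefin metathesis is run twice by one ruthenium alkylidene: [2+2] cycloaddition and cycloreversion first join one vinyl group of the C2–C1–C6 carbinol to one vinyl group of the C3–C4–C5 carbinol (C2=C3, loss of ethene), then the two remaining vinyl groups of 7 meet across the ring (C5=C6, loss of ethene). The closest known reaction type is temporary silicon-tethered ring-closing metathesis of bis-alkoxysilanes made from penta-1,4-dien-3-ol. The first closure gives the eight-membered 1,3-dioxa-2-silacyclooct-5-ene as its Z-alkene, and the second is a transannular closure of the six-membered carbocycle that leaves the CH2–O–Si–O chain as a four-atom bridge over C1 and C4. No reagent fixes a configuration: C1 and C4 are set relative to each other by the bridge, since only the isomer of 7 with both vinyl groups on one face can close, and the other isomer is returned to 6 by the liberated ethene through the reversible first closure. The step needs pairing of unlike carbinols and cyclisation over chain growth; two vinyl groups on one carbinol carbon could only give a cyclopropene, so cross pairing is the only ring-forming path, and high dilution, the fully substituted C1 and its free allylic hydroxyl favour cyclisation. The bridge also blocks loss of water to an arene, because that arene would be a paracyclophane with a four-atom bridge.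

Step 4
Reactants: 8 bridged diene
Product: 9 1-(hydroxymethyl)cyclohexa-2,5-diene-1,4-diol (CH2OH cis to 4-OH; achiral)
Conditions: Bu4NF (2.2 equiv), THF, 0 °C; then H2O
Reagents that add atoms: none
Why: Fluoride cleavage of both Si–O bonds (desilylation) frees the C7 and C4 hydroxyls with their cis relation intact, and the absence of acid should keep the doubly allylic diol from losing water to an arene.

Step 5
Reactants: 9 1-(hydroxymethyl)cyclohexa-2,5-diene-1,4-diol
Product: 10 [4-(benzoyloxy)-1-hydroxycyclohexa-2,5-dien-1-yl]methyl benzoate (CH2OBz cis to 4-OBz; achiral)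
Conditions: BzCl (2.1 equiv), pyridine, CH2Cl2, −20 to 0 °C
Reagents that add atoms: benzoyl chloride O=C(Cl)c1ccccc1
Why: Acylation in pyridine esterifies the primary C7–OH and the secondary C4–OH while the tertiary C1–OH is too hindered to react, and no stereocentre is touched.

Step 6
Reactants: 10 dienol dibenzoate
Product: 11 (1S,4R,5S,6S)-5,6-epoxide of 10 (epoxide on the face of C1–OH; trans to C4–OBz)
Conditions: Hf(OtBu)4 (10 mol %), trans-N,N'-dihydroxy-N,N'-bis(diphenylacetyl)cyclohexane-1,2-diamine (11 mol %, enantiomer chosen for the configuration of 11), MgO, cumene hydroperoxide (1.3 equiv), toluene, 0 °C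
Reagents that add atoms: cumene hydroperoxide CC(C)(OO)c1ccccc1
Why: Hydroxy-directed catalytic asymmetric epoxidation of a tertiary allylic alcohol (metal–bishydroxamic acid type): the hafnium alkoxide of C1–OH delivers oxygen to the lower face, which is also free of both ester groups, the chiral ligand chooses between the two enantiotopic alkenes and so sets C5 and C6 and makes C1 and C4 stereogenic, and the minor enantiomer should be drained faster into the bis-epoxide.

Step 7
Reactants: 11 epoxide dibenzoate
Product: 13 target [(1S,4R,5S,6S)-4-(benzoyloxy)-1,5,6-trihydroxycyclohex-2-en-1-yl]methyl benzoate, via orthoacid 12 (not isolated)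
Conditions: HClO4 (5 mol %), THF–H2O 4:1, 0 °C to rt
Reagents that add atoms: water O
Why: Acid-catalysed anti opening of the epoxide with anchimeric assistance: the C4 benzoate, trans to the epoxide, attacks C5 from the upper face (five-membered 1,3-dioxolan-2-ylium, inversion at C5) while C6–O keeps its configuration, and water gives orthoacid 12, which should collapse to the pseudoaxial C4 ester and the equatorial C5 hydroxyl; direct attack of water at the less hindered C5 gives the same product.

Compound list
1 | ethyl glycolate | CCOC(=O)CO | starting material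
2 | vinylmagnesium bromide | C=C[Mg]Br | starting material
3 | 2-ethenylbut-3-ene-1,2-diol | OCC(O)(C=C)C=C | intermediate
4 | penta-1,4-dien-3-ol | C=CC(O)C=C | starting material
5 | chlorodi(propan-2-yl)(penta-1,4-dien-3-yloxy)silane | C=CC(C=C)O[Si](Cl)(C(C)C)C(C)C | intermediate
6 | 2-ethenyl-1-{[di(propan-2-yl)(penta-1,4-dien-3-yloxy)silyl]oxy}but-3-en-2-ol | C=CC(C=C)O[Si](C(C)C)(C(C)C)OCC(O)(C=C)C=C | intermediate
7 | (Z)-4,7-diethenyl-2,2-di(propan-2-yl)-1,3-dioxa-2-silacyclooct-5-en-7-ol, both vinyl groups on one face (racemic, one enantiomer drawn) | C=C[C@H]1/C=C\[C@@](O)(C=C)CO[Si](C(C)C)(C(C)C)O1 | intermediate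
8 | 3,3-di(propan-2-yl)-2,4-dioxa-3-silabicyclo[4.2.2]deca-7,9-dien-6-ol (achiral; the bridge holds C7 and the C4 oxygen on one face) | OC12C=CC(C=C1)O[Si](C(C)C)(C(C)C)OC2 | intermediate
9 | 1-(hydroxymethyl)cyclohexa-2,5-diene-1,4-diol, CH2OH cis to 4-OH (achiral) | OC[C@@]1(O)C=C[C@@H](O)C=C1 | intermediate
10 | [4-(benzoyloxy)-1-hydroxycyclohexa-2,5-dien-1-yl]methyl benzoate, CH2OBz cis to 4-OBz (achiral) | O=C(OC[C@@]1(O)C=C[C@@H](OC(=O)c2ccccc2)C=C1)c1ccccc1 | intermediate
11 | [(1S,2S,5R,6S)-5-(benzoyloxy)-2-hydroxy-7-oxabicyclo[4.1.0]hept-3-en-2-yl]methyl benzoate | O=C(OC[C@@]1(O)C=C[C@@H](OC(=O)c2ccccc2)[C@@H]2O[C@H]12)c1ccccc1 | intermediate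
12 | cis-fused 2-hydroxy-2-phenyl-1,3-dioxolane on O4 and O5 (orthoacid; 6-OH on the lower face) | O=C(OC[C@@]1(O)C=C[C@H]2OC(O)(c3ccccc3)O[C@H]2[C@@H]1O)c1ccccc1 | intermediate
13 | [(1S,4R,5S,6S)-4-(benzoyloxy)-1,5,6-trihydroxycyclohex-2-en-1-yl]methyl benzoate | O=C(OC[C@@]1(O)C=C[C@@H](OC(=O)c2ccccc2)[C@@H](O)[C@@H]1O)c1ccccc1 | target

Total step count: 7. Longest linear sequence: 7 steps (1 → 3 → 6 → 8 → 9 → 10 → 11 → 13).

Steps most likely to fail

Step 3. The tandem may stop after the first closure, chains may grow by intermolecular metathesis, or the strain of the bridge may hold back the second closure. The fallback sets out from 6 and comes back at 9. It separates the two closures and runs the second one without the bridge. Tetraene 6 is closed once (first-generation Grubbs catalyst, CH2Cl2, 40 °C) and silaketal 7 is isolated. The isomer of 7 with both vinyl groups on one face is separated. Bu4NF then frees the (Z)-configured triene triol F1. A ring-closing metathesis of this 1,4,7-triene (second-generation Grubbs catalyst, CH2Cl2, 40 °C) gives 9.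

Step 6. The catalyst may discriminate poorly between the two enantiotopic alkenes, or the Lewis-acidic metal may trigger loss of water from the doubly allylic carbinol. The fallback sets out from 9 and comes back at 11. It breaks the symmetry at the dienone level by nucleophilic instead of electrophilic epoxidation.
- MnO2 oxidises the doubly allylic C4–OH of 9 to the quinol dienone F2.
- BzCl in pyridine gives its primary benzoate F3.
- Tartrate-modified trityl hydroperoxide (Ph3COOH, NaN(SiMe3)2, L-diisopropyl tartrate, toluene, −50 °C), anchored on C1–OH, epoxidises one enone to the epoxy enone F4.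
- Luche reduction (NaBH4, CeCl3·7H2O, MeOH, −78 °C) from the face opposite to the epoxide gives the cis-epoxy alcohol F5.
- A Mitsunobu reaction (PhCO2H, PPh3, DIAD, THF) inverts C4 and gives 11.

Step 7. Three processes could spoil this step: opening at C6 through six-membered participation of the C7 benzoate, a benzoyl shift from O4 to O5 in the orthoacid, or ionisation of the tertiary allylic C1–OH in aqueous acid. The fallback sets out from 11 and comes back at 13. It replaces hydrolysis by non-aqueous acidolysis with an external carboxylate, followed by chemoselective solvolysis. CF3CO2H (1.1 equiv, CH2Cl2, −20 °C) opens the epoxide at C5 to the C5 trifluoroacetate F6. NaHCO3 in MeOH at 0 °C then removes only this activated ester and leaves both benzoates in place.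

Further compounds
F1 | step 3 | (Z)-3-(hydroxymethyl)octa-1,4,7-triene-3,6-diol, relative configuration as in 7 (racemic) | C=C[C@H](O)/C=C\[C@](O)(CO)C=C
F2 | step 6 | 4-hydroxy-4-(hydroxymethyl)cyclohexa-2,5-dien-1-one | O=C1C=CC(O)(CO)C=C1
F3 | step 6 | (1-hydroxy-4-oxocyclohexa-2,5-dien-1-yl)methyl benzoate | O=C(OCC1(O)C=CC(=O)C=C1)c1ccccc1
F4 | step 6 | 5,6-epoxy enone, epoxide on the face of C1–OH | O=C(OC[C@@]1(O)C=CC(=O)[C@@H]2O[C@H]12)c1ccccc1
F5 | step 6 | 5,6-epoxy-4-ol, C4–OH cis to the epoxide | O=C(OC[C@@]1(O)C=C[C@H](O)[C@@H]2O[C@H]12)c1ccccc1
F6 | step 7 | C5 trifluoroacetate of the target | O=C(OC[C@@]1(O)C=C[C@@H](OC(=O)c2ccccc2)[C@@H](OC(=O)C(F)(F)F)[C@@H]1O)c1ccccc1
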